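**Plan**

1. Late cuts: the O8 and O9 acyl groups, C11=C13 (carried as a Me2NCH2 Mannich adduct), and C10–C14 (CHO from a C10 enol triflate and CO).
2. Ring: the 1,5-diene C10=C1–C2–C3–C4=C5 of the ten-membered ring is read as the product of a [3,3] shift. Cutting C2–C3 and joining C5–C10 gives a cyclohexane (C5–C10) bearing a 10-vinyl, a 10-oxido and a cis 5-isopropenyl group.
3. That cyclohexane is cut at C7–C11/O6–C12 (butenolide from a C6-hydroxy C7-ketone), C5–C4 (conjugate addition), C10–O/C7–O (O2 across a ring diene) and C10–C1 (cross-coupling), back to the cis-dihydrodiol of bromobenzene.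
4. Forward order: six-membered ring (bought), then the γ-lactone fused to it, then the ten-membered ring by four-carbon ring expansion, then enal, esters and α-methylene lactone.
5. Stereochemistry: C8/C9 from the enzymatic arene cis-dihydroxylation; C10, C5, C6, C7 by substrate control on the cyclohexane; Z-C4=C5 by transfer from C5/C10 in the sigmatropic step; C1=C10 by kinetic enolisation in the ring; C2' from (S)-2-hydroxy-2-methylbutanoic acid.
6. Enabling feature: C5 and C10, the two ends of the ring 1,5-diene, flank the whole stereogenic segment C6–C9, so the [3,3] precursor is a chair cyclohexane on which all four stereocentres are set before the macrocycle exists.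

Key step: step 9

Remark 1: germacranolide numbering is used throughout (ring C1–C10, lactone C11/C12, methylene C13, formyl C14, methyl C15; six-membered intermediates are ring C5–C10). β is the ring face carrying O8 and O9 (later also C11, vinyl, isopropenyl); α is the opposite face (O6, O10, H5, H7).
Remark 2: diol 1 (the microbial oxidation product of bromobenzene) and acid 23 are taken as purchasable; 1 is otherwise made by whole-cell dihydroxylation of bromobenzene.

**Route**

Step 1
Reactants: 1 (1S,2S)-3-bromocyclohexa-3,5-diene-1,2-diol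
Product: 2 8-O-TBS ether of 1 (9-OH free)
Conditions: TBSCl (1.05 equiv), imidazole, DMF, −20 °C
Reagents that add atoms: tert-butyldimethylsilyl chloride, CC(C)(C)[Si](C)(C)Cl
Why: Silylation with a bulky silyl chloride should take the hydroxyl remote from bromine (C8–OH), because the C9 hydroxyl is flanked and deactivated by the C–Br carbon; no stereocentre is touched.

Step 2
Reactants: 2 8-O-TBS ether of 1
Product: 3 8-O-TBS 9-O-MOM bis-ether of 1
Conditions: MOMCl, i-Pr2NEt, Bu4NI (cat.), CH2Cl2, 0 °C to rt
Reagents that add atoms: chloromethyl methyl ether, COCCl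
Why: Alkylation of the remaining C9 hydroxyl under amine base (acetal ether formation) should give a small, base-stable ether orthogonal to the silyl ether, so that O8 and O9 can later be acylated one after the other.

Step 3
Reactants: 3 8-O-TBS 9-O-MOM bis-ether of 1
Product: 4 10-vinyl diene (Br of 3 replaced by CH=CH2)
Conditions: CH2=CHSnBu3, Pd2(dba)3 (cat.), AsPh3, CuI, NMP, 40 °C
Reagents that add atoms: tributyl(vinyl)stannane, C=C[Sn](CCCC)(CCCC)CCCC
Why: Stille coupling of the vinyl bromide should install C1–C2 at C10 under mild, non-basic conditions that leave the heat- and acid-sensitive diene intact.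

Step 4
Reactants: 4 10-vinyl diene
Product: 7 10α-(trimethylsilyloxy)-10β-vinyl-9β-MOMO-8β-TBSO-cyclohex-5-en-7-one, via endoperoxide 5 (not isolated), via hydroxy enone 6 (not isolated)
Conditions: O2, TPP (cat.), hν, CH2Cl2, −78 °C; then Et3N, 0 °C to rt; then N-(trimethylsilyl)imidazole, rt
Reagents that add atoms: oxygen, O=O; N-(trimethylsilyl)imidazole, C[Si](C)(C)n1ccnc1
Why: Singlet oxygen should add [4+2] across the s-cis ring diene (C10 to C7) on the α face, anti to the β-oriented OTBS and OMOM groups, which sets the quaternary C10–O stereocentre; Kornblum–DeLaMare rearrangement with Et3N can only remove the single α-hydrogen at C7 and so gives the C7 ketone and the C10 tertiary alcohol regiospecifically, and the alcohol is then capped as its TMS ether.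

Step 5
Reactants: 7 10-O-TMS hydroxy enone
Product: 10 6α,10α-dihydroxy-5β-isopropenyl-10β-vinyl-9β-MOMO-8β-TBSO-cyclohexan-7-one, via silyl enol ether 8 (not isolated), via silyloxy ketone 9 (not isolated)
Conditions: CH2=C(Me)MgBr, CuBr·SMe2 (20 mol%), TMSCl, THF, −78 °C; then DMDO, acetone/CH2Cl2, −78 to 0 °C; then citric acid, MeOH, rt
Reagents that add atoms: isopropenylmagnesium bromide, C=C(C)[Mg]Br; dimethyldioxirane, CC1(C)OO1
Why: Copper-catalysed conjugate addition with TMSCl should deliver the isopropenyl group to C5 anti to the pseudo-axial C10–OSiMe3 bond (β face, cis to vinyl) in the half-chair that keeps vinyl and OTBS pseudo-equatorial, as is usual for γ-silyloxy cyclohexenones, and Rubottom oxidation of the silyl enol ether then places O6 on the α face, anti to the C5 and C8 substituents, before mild acid removes both TMS groups.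

Step 6
Reactants: 10 α-hydroxy ketone diol
Product: 12 butenolide (7(11)-en-12,6α-olide), via phosphorane ester 11 (not isolated)
Conditions: Ph3P=C=C=O (1.1 equiv), toluene, 100 °C
Reagents that add atoms: (triphenylphosphoranylidene)ketene, O=C=C=P(c1ccccc1)(c1ccccc1)c1ccccc1
Why: The secondary α-ketol hydroxyl adds to the cumulated ylide to give an ester-stabilised phosphorane that closes onto the adjacent C7 ketone by intramolecular Wittig olefination (butenolide synthesis from α-hydroxy ketones), forming the five-membered lactone ring O6–C12–C11=C7–C6 without engaging the hindered tertiary alcohol.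

Step 7
Reactants: 12 butenolide
Product: 13 trans-fused γ-lactone (12,6α-olide, H7α)
Conditions: [(Ph3P)CuH]6 (5 mol%), PhMe2SiH, t-BuOH, toluene, rt
Reagents that add atoms: none
Why: Copper hydride conjugate reduction of the β-substituted butenolide should deliver hydride to C7 from the α face, anti to the C8 silyloxy group and the β substituents at C5 and C9, which gives H7α and hence the trans-fused lactone with C11 on the β face, while the unactivated vinyl and isopropenyl groups are not reduced.

Step 8
Reactants: 13 trans-fused γ-lactone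
Product: 15 11-(dimethylaminomethyl) lactone, via dilithium alkoxide-enolate 14 (not isolated)
Conditions: LDA (2.2 equiv), THF, −78 °C; then CH2=NMe2+ I−, −78 to 0 °C
Reagents that add atoms: N,N-dimethylmethyleneiminium iodide, C=[N+](C)C.[I-]
Why: Double deprotonation (alkoxide, then lactone enolate) and Mannich reaction with the preformed iminium salt should install C13 on the enolate face anti to C8 as a latent α-methylene unit, whose C11 configuration is of no consequence because it is removed in the last step.

Step 9
Reactants: 15 11-(dimethylaminomethyl) lactone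
Product: 18 ten-membered (4Z)-10-ketone, via potassium alkoxide 16 (not isolated), via potassium enolate 17 (not isolated)
Conditions: KHMDS (1.1 equiv), 18-crown-6, THF, −78 to 40 °C; then AcOH, −78 °C
Reagents that add atoms: none
Why: Deprotonation of the tertiary C10 alcohol gives a potassium alkoxide in which the 3-oxido-1,5-diene C2=C1–C10(O−)–C5–C4(Me)=C3 undergoes a concerted [3,3] shift (anionic oxy-Cope rearrangement, the reaction type by which 1,2-dialkenylcyclohexanols are expanded to cyclodec-5-enones) that breaks C5–C10 and forms C2–C3. The ten-membered carbocycle is thereby closed by a four-carbon ring expansion through a six-centre chair transition state built on the existing cyclohexane, not by an end-to-end cyclisation, which avoids the entropic and transannular penalty of a direct medium-ring closure. No sp3 stereocentre is formed or touched, so C6, C7, C8 and C9, all set on the rigid six-membered ring, pass unchanged into the macrocycle, while the two stereocentres that are consumed (C5 and C10) are translated into alkene geometry. The selectivity needed is the Z (ring-cis) C4=C5 geometry, and it is secured by the cis relationship of the two alkenyl groups together with the trans-fused lactone, which locks the chair with equatorial isopropenyl and axial vinyl, so that C6 is pseudo-axial at C5 in the transition state and ends cis to C3, whereas the ring-flipped chair that would give the E isomer is not accessible. The regiodefined C1=C10 enolate is protonated cold to the ketone because its ring-trans geometry from the chair is not the one wanted in the enal, and irreversible enolate formation together with relief of the syn-axial vinyl/silyloxy interaction should drive the rearrangement.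

Step 10
Reactants: 18 ten-membered (4Z)-10-ketone
Product: 20 C10 enol triflate (1(10)-ene ring-cis), via lithium enolate 19 (not isolated)
Conditions: LiHMDS (1.1 equiv), THF, −78 °C; then N-(5-chloropyridin-2-yl)bis(trifluoromethanesulfonyl)imide, −78 to −20 °C
Reagents that add atoms: N-(5-chloropyridin-2-yl)bis(trifluoromethanesulfonyl)imide, FC(F)(F)S(=O)(=O)N(c1ccc(Cl)cn1)S(=O)(=O)C(F)(F)F
Why: Kinetic deprotonation with a hindered lithium amide should occur at the unhindered C1 methylene and not at the alkoxy-bearing C9 or the lactone methine, and in a ten-membered ring that already holds a cis alkene the ring-cis enolate (O trans to C2) is the low-strain geometry, so that O-sulfonylation (enol triflate formation) fixes C1=C10 with the geometry of the target.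

Step 11
Reactants: 20 C10 enol triflate
Product: 21 enal (C14 aldehyde on C10)
Conditions: Pd(PPh3)4 (5 mol%), CO (1 atm), Bu3SnH (slow addition), LiCl, THF, 50 °C
Reagents that add atoms: carbon monoxide, [C-]#[O+]
Why: Palladium-catalysed reductive carbonylation of the enol triflate (oxidative addition, CO insertion, hydride transfer from tin to the acylpalladium) should give the α,β-unsaturated aldehyde with retention of double-bond geometry and installs C14.

Step 12
Reactants: 21 enal
Product: 22 8β-hydroxy enal
Conditions: HF·pyridine, pyridine, THF, 0 °C to rt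
Reagents that add atoms: none
Why: Buffered HF·pyridine should cleave the secondary silyl ether at O8 while the MOM ether, the enal, the lactone and the acid-sensitive 1,5-diene are left untouched.

Step 13
Reactants: 23 (S)-2-hydroxy-2-methylbutanoic acid
Product: 24 (S)-2-acetoxy-2-methylbutanoic acid
Conditions: AcCl (neat), 45 °C; then H2O
Reagents that add atoms: acetyl chloride, CC(=O)Cl
Why: Acetyl chloride acylates the tertiary hydroxyl of the α-hydroxy acid (O-acetylation, any mixed anhydride being hydrolysed on work-up) without risk to the quaternary stereocentre, which cannot epimerise.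

Step 14
Reactants: 22 8β-hydroxy enal; 24 (S)-2-acetoxy-2-methylbutanoic acid
Product: 26 8-O-[(S)-2-acetoxy-2-methylbutanoyl] 9-O-MOM enal, via acid chloride 25 (not isolated)
Conditions: 24, (COCl)2, DMF (cat.), CH2Cl2, 0 °C to rt; then 22, DMAP, Et3N, CH2Cl2, 0 to 40 °C
Reagents that add atoms: none
Why: The acid chloride formed in the flask should acylate the hindered C8 hydroxyl under nucleophilic catalysis by DMAP (esterification), and since this is the only free hydroxyl the regiochemistry of the two esters is fixed by the protecting-group pattern.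

Step 15
Reactants: 26 8-ester 9-O-MOM enal
Product: 27 9β-hydroxy 8-ester
Conditions: Me2BBr, CH2Cl2, −78 °C; then THF/aq. NaHCO3
Reagents that add atoms: none
Why: Dimethylboron bromide cleaves the MOM acetal at −78 °C by coordination to the acetal oxygen and bromide transfer (Lewis-acid acetal cleavage), conditions under which esters, the lactone and the allylic C9–O bond should survive and the hindered C8 ester should not migrate.

Step 16
Reactants: 27 9β-hydroxy 8-ester
Product: 28 9-O-acetyl 8-ester (13-dimethylamino-11,13-dihydro form of the target)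
Conditions: Ac2O, pyridine, DMAP (cat.), CH2Cl2, 0 °C
Reagents that add atoms: acetic anhydride, CC(=O)OC(C)=O
Why: DMAP-catalysed acetylation of the freed C9 hydroxyl should complete the acylation pattern with no acyl scrambling, since no free hydroxyl remains afterwards.

Step 17
Reactants: 28 9-O-acetyl 8-ester Mannich base
Product: 30 target CNP0499875.1, via ammonium iodide 29 (not isolated)
Conditions: MeI, acetone, rt; then aq. NaHCO3, EtOAc, rt
Reagents that add atoms: none
Why: Quaternisation of the tertiary amine followed by mild base should trigger E1cB elimination of trimethylamine from the β-ammonio lactone (Mannich-base route to α-methylene lactones), unveiling C11=C13 last so that the Michael acceptor never meets the organometallic, hydride or strongly basic steps.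

**Compound list**

1 | (1S,2S)-3-bromocyclohexa-3,5-diene-1,2-diol (C8-OH, C9-OH, C10-Br) | BrC1=CC=C[C@H](O)[C@@H]1O | starting material
2 | 8-O-TBS ether of 1 (9-OH free) | BrC1=CC=C[C@H](O[Si](C)(C)C(C)(C)C)[C@@H]1O | intermediate
3 | 8-O-TBS 9-O-MOM bis-ether of 1 | BrC1=CC=C[C@H](O[Si](C)(C)C(C)(C)C)[C@@H]1OCOC | intermediate
4 | 10-vinyl diene (triene C2=C1–C10=C5–C6=C7; 8β-OTBS, 9β-OMOM) | C=CC1=CC=C[C@H](O[Si](C)(C)C(C)(C)C)[C@@H]1OCOC | intermediate
5 | 7α,10α-endoperoxide of 4 (2,3-dioxabicyclo[2.2.2]oct-5-ene) | C=C[C@]12OO[C@H](C=C1)[C@H](O[Si](C)(C)C(C)(C)C)[C@@H]2OCOC | intermediate (not isolated)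
6 | 10α-hydroxy-10β-vinyl-9β-MOMO-8β-TBSO-cyclohex-5-en-7-one | C=C[C@]1(O)C=CC(=O)[C@H](O[Si](C)(C)C(C)(C)C)[C@@H]1OCOC | intermediate (not isolated)
7 | 10-O-TMS ether of 6 | C=C[C@]1(O[Si](C)(C)C)C=CC(=O)[C@H](O[Si](C)(C)C(C)(C)C)[C@@H]1OCOC | intermediate
8 | 5β-isopropenyl C6=C7 trimethylsilyl enol ether (10-OTMS) | C=C(C)[C@@H]1C=C(O[Si](C)(C)C)[C@H](O[Si](C)(C)C(C)(C)C)[C@H](OCOC)[C@@]1(C=C)O[Si](C)(C)C | intermediate (not isolated)
9 | 5β-isopropenyl-6α,10α-bis(trimethylsilyloxy) 7-ketone | C=C(C)[C@@H]1[C@@H](O[Si](C)(C)C)C(=O)[C@H](O[Si](C)(C)C(C)(C)C)[C@H](OCOC)[C@@]1(C=C)O[Si](C)(C)C | intermediate (not isolated)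
10 | 6α,10α-dihydroxy-5β-isopropenyl-10β-vinyl-9β-MOMO-8β-TBSO-cyclohexan-7-one | C=C(C)[C@@H]1[C@@H](O)C(=O)[C@H](O[Si](C)(C)C(C)(C)C)[C@H](OCOC)[C@@]1(C=C)O | intermediate
11 | 6-O-[(triphenylphosphoranylidene)acetyl] ester of 10 | C=C(C)[C@@H]1[C@@H](OC(=O)C=P(c2ccccc2)(c2ccccc2)c2ccccc2)C(=O)[C@H](O[Si](C)(C)C(C)(C)C)[C@H](OCOC)[C@@]1(C=C)O | intermediate (not isolated)
12 | butenolide: 7(11)-en-12,6α-olide with 5β-isopropenyl, 10α-OH, 10β-vinyl, 8β-OTBS, 9β-OMOM | C=C(C)[C@@H]1[C@H]2OC(=O)C=C2[C@H](O[Si](C)(C)C(C)(C)C)[C@H](OCOC)[C@@]1(C=C)O | intermediate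
13 | trans-fused γ-lactone (12,6α-olide, H7α, C11H2) | C=C(C)[C@@H]1[C@H]2OC(=O)C[C@@H]2[C@H](O[Si](C)(C)C(C)(C)C)[C@H](OCOC)[C@@]1(C=C)O | intermediate
14 | dilithium salt of 13 (C10 alkoxide, lactone enolate) | C=C(C)[C@@H]1[C@H]2OC([O-])=C[C@@H]2[C@H](O[Si](C)(C)C(C)(C)C)[C@H](OCOC)[C@@]1(C=C)[O-].[Li+].[Li+] | intermediate (not isolated)
15 | 11-(dimethylaminomethyl) lactone (C13 on the face of H7) | C=C(C)[C@@H]1[C@H]2OC(=O)[C@@H](CN(C)C)[C@@H]2[C@H](O[Si](C)(C)C(C)(C)C)[C@H](OCOC)[C@@]1(C=C)O | intermediate
16 | potassium C10-alkoxide of 15 | C=C(C)[C@@H]1[C@H]2OC(=O)[C@@H](CN(C)C)[C@@H]2[C@H](O[Si](C)(C)C(C)(C)C)[C@H](OCOC)[C@@]1(C=C)[O-].[K+] | intermediate (not isolated)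
17 | potassium enolate of 18 (C1=C10 ring-trans, O cis to C2) | CN(C)C[C@@H]1C(=O)O[C@@H]2/C=C(/C)CC/C=C(\[O-])[C@@H](OCOC)[C@@H](O[Si](C)(C)C(C)(C)C)[C@@H]12.[K+] | intermediate (not isolated)
18 | ten-membered ketone: (4Z)-13-dimethylamino-9β-MOMO-8β-TBSO-10-oxo-14-norgermacr-4-en-12,6α-olide | CN(C)C[C@@H]1C(=O)O[C@@H]2/C=C(/C)CCCC(=O)[C@@H](OCOC)[C@@H](O[Si](C)(C)C(C)(C)C)[C@@H]12 | intermediate
19 | lithium enolate of 18 (C1=C10 ring-cis) | CN(C)C[C@@H]1C(=O)O[C@@H]2/C=C(/C)CC/C=C(/[O-])[C@@H](OCOC)[C@@H](O[Si](C)(C)C(C)(C)C)[C@@H]12.[Li+] | intermediate (not isolated)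
20 | C10 enol triflate (1(10),4-diene, both ring-cis) | CN(C)C[C@@H]1C(=O)O[C@@H]2/C=C(/C)CC/C=C(/OS(=O)(=O)C(F)(F)F)[C@@H](OCOC)[C@@H](O[Si](C)(C)C(C)(C)C)[C@@H]12 | intermediate
21 | enal (C14 aldehyde on C10; 8β-OTBS, 9β-OMOM) | CN(C)C[C@@H]1C(=O)O[C@@H]2/C=C(/C)CC/C=C(/C=O)[C@@H](OCOC)[C@@H](O[Si](C)(C)C(C)(C)C)[C@@H]12 | intermediate
22 | 8β-hydroxy enal (9β-OMOM) | CN(C)C[C@@H]1C(=O)O[C@@H]2/C=C(/C)CC/C=C(/C=O)[C@@H](OCOC)[C@@H](O)[C@@H]12 | intermediate
23 | (S)-2-hydroxy-2-methylbutanoic acid | OC(=O)[C@](C)(CC)O | starting material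
24 | (S)-2-acetoxy-2-methylbutanoic acid | OC(=O)[C@](C)(CC)OC(C)=O | intermediate
25 | (S)-2-acetoxy-2-methylbutanoyl chloride | ClC(=O)[C@](C)(CC)OC(C)=O | intermediate (not isolated)
26 | 8-O-[(S)-2-acetoxy-2-methylbutanoyl] 9-O-MOM enal | CN(C)C[C@@H]1C(=O)O[C@@H]2/C=C(/C)CC/C=C(/C=O)[C@@H](OCOC)[C@@H](OC(=O)[C@](C)(CC)OC(C)=O)[C@@H]12 | intermediate
27 | 9β-hydroxy 8-ester | CN(C)C[C@@H]1C(=O)O[C@@H]2/C=C(/C)CC/C=C(/C=O)[C@@H](O)[C@@H](OC(=O)[C@](C)(CC)OC(C)=O)[C@@H]12 | intermediate
28 | 9-O-acetyl 8-ester, 13-dimethylamino-11,13-dihydro form of the target | CN(C)C[C@@H]1C(=O)O[C@@H]2/C=C(/C)CC/C=C(/C=O)[C@@H](OC(C)=O)[C@@H](OC(=O)[C@](C)(CC)OC(C)=O)[C@@H]12 | intermediate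
29 | trimethylammonium iodide of 28 | C[N+](C)(C)C[C@@H]1C(=O)O[C@@H]2/C=C(/C)CC/C=C(/C=O)[C@@H](OC(C)=O)[C@@H](OC(=O)[C@](C)(CC)OC(C)=O)[C@@H]12.[I-] | intermediate (not isolated)
30 | CNP0499875.1 | C=C1C(=O)O[C@@H]2/C=C(/C)CC/C=C(/C=O)[C@@H](OC(C)=O)[C@@H](OC(=O)[C@](C)(CC)OC(C)=O)[C@@H]12 | target

**Count and risks**

Total steps: 17. Longest linear sequence: 16 (steps 1–12 and 14–17; step 13 prepares the side-chain acid).

Steps most likely to fail:

1. Step 5. The conjugate addition may show poor or reversed facial selectivity (attack syn to the silyloxy group, pushed by the β-oriented C9 ether and the vinyl group). That would place the isopropenyl group trans to vinyl, an arrangement that cannot reach the Cope transition state from the lactone-locked chair. The fallback sets out from 7 and returns at 10. The same addition is run and the silyl enol ether, now the C5 epimer F1, is dehydrogenated (Pd(OAc)2, MeCN, Saegusa–Ito oxidation) to the 5-isopropenyl enone F2, in which C5 is trigonal and the isopropenyl group is twisted out of conjugation by the quaternary C10. Copper hydride ([(Ph3P)CuH]6 cat., PhMe2SiH) should then deliver hydride to C5 from the same α face that the cuprate had preferred, which puts the isopropenyl group on the β face. The resulting dimethylphenylsilyl enol ether F3 is oxidised (DMDO, then citric acid/MeOH) to 10.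

2. Step 9. The naked alkoxide may trigger retro-Mannich loss of dimethylamine or attack the lactone before the congested substrate rearranges. The fallback sets out from 13 and returns at 18, and replaces the anionic process by a neutral thermal one. The tertiary alcohol is silylated (N-(trimethylsilyl)imidazole) to the TMS ether F4. Heating (toluene, sealed tube, about 200 °C; siloxy-Cope rearrangement through the same lactone-locked chair) should give the ring-expanded trimethylsilyl enol ether F5. With the ketone thus masked, the lactone is aminomethylated (LDA, then CH2=NMe2+ I−) to the Mannich base F6. Citric acid in MeOH then frees ketone 18.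

3. Step 10. Enolisation may go partly towards C9 (with β-elimination of the C8 silyloxy group) or give the ring-trans enolate. The fallback sets out from 15 and returns at 21, and uses the regiodefined enolate of the sigmatropic step instead of a second deprotonation. After the rearrangement of step 9, enolate 17 is trapped in the flask with PhNTf2 to give the ring-trans enol triflate F7. Carbonylation as in step 11 should give the ring-trans enal F8. F8 is then equilibrated by reversible conjugate addition of a catalytic thiol (PhSH, Et3N, THF, rt) to the ring-cis enal 21, which should be favoured because it has the formyl group trans to C2 and a cis,cis-cyclodeca-1,5-diene; no α-methylene lactone is present at this stage to compete.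

**Further compounds**

F1 | step 5 | C5 epimer of silyl enol ether 8 (5α-isopropenyl) | C=C(C)[C@H]1C=C(O[Si](C)(C)C)[C@H](O[Si](C)(C)C(C)(C)C)[C@H](OCOC)[C@@]1(C=C)O[Si](C)(C)C
F2 | step 5 | 5-isopropenyl-10α-(trimethylsilyloxy)-10β-vinyl-9β-MOMO-8β-TBSO-cyclohex-5-en-7-one | C=C(C)C1=CC(=O)[C@H](O[Si](C)(C)C(C)(C)C)[C@H](OCOC)[C@@]1(C=C)O[Si](C)(C)C
F3 | step 5 | 5β-isopropenyl C6=C7 dimethylphenylsilyl enol ether (10-OTMS) | C=C(C)[C@@H]1C=C(O[Si](C)(C)c2ccccc2)[C@H](O[Si](C)(C)C(C)(C)C)[C@H](OCOC)[C@@]1(C=C)O[Si](C)(C)C
F4 | step 9 | 10-O-TMS ether of lactone 13 | C=C(C)[C@@H]1[C@H]2OC(=O)C[C@@H]2[C@H](O[Si](C)(C)C(C)(C)C)[C@H](OCOC)[C@@]1(C=C)O[Si](C)(C)C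
F5 | step 9 | ten-membered (4Z)-diene C10 trimethylsilyl enol ether (C1=C10 ring-trans), lactone C11H2 | C1C(=O)O[C@@H]2/C=C(/C)CC/C=C(\O[Si](C)(C)C)[C@@H](OCOC)[C@@H](O[Si](C)(C)C(C)(C)C)[C@@H]12
F6 | step 9 | 11-(dimethylaminomethyl) derivative of F5 | CN(C)C[C@@H]1C(=O)O[C@@H]2/C=C(/C)CC/C=C(\O[Si](C)(C)C)[C@@H](OCOC)[C@@H](O[Si](C)(C)C(C)(C)C)[C@@H]12
F7 | step 10 | ring-trans C10 enol triflate (C1=C10 isomer of 20) | CN(C)C[C@@H]1C(=O)O[C@@H]2/C=C(/C)CC/C=C(\OS(=O)(=O)C(F)(F)F)[C@@H](OCOC)[C@@H](O[Si](C)(C)C(C)(C)C)[C@@H]12
F8 | step 10 | ring-trans enal (C1=C10 isomer of 21) | CN(C)C[C@@H]1C(=O)O[C@@H]2/C=C(/C)CC/C=C(\C=O)[C@@H](OCOC)[C@@H](O[Si](C)(C)C(C)(C)C)[C@@H]12
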